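**Plan**
- Numbering is that of benzofuran (O1 to C7a); ring A is the benzo ring and ring B the 2-aryl ring. The last cut only unmasks the C3 aldehyde (from a dimethyl acetal) and the ring B phenol (from a MOM ether).
- Ring A is cut at C4–C5, C6–C7 and C3a–C4, together with C7–C7a, which a Wolff shift makes. This leads to a 2-(diazoacetyl)furan and the ynol ether MeO–C≡C–CH2CH=CMe2.
- Enabling feature: between furan carbons C3a and C7a, ring A carries C4–OH, C5–prenyl, C6–OMe and C7–H in unbroken order. This is the sequence ketene C=O, alkyne C–R, alkyne C–OMe, ketene CH that a furylketene and an ynol ether lay down.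
- The furan is cut at C2–C1′ (Suzuki coupling) and at C3–CHO (bromine–magnesium exchange, then DMF), back to methyl 4,5-dibromofuran-2-carboxylate. The ynol ether is cut at its propargylic C–C bond to methoxyacetylene and prenyl bromide.
- Forward: ring B and the furan are bought and joined (steps 1–3), and the furan is dressed as acetal and diazoketone (steps 4–7). The ynol ether is made aside (steps 8–9), ring A closes in step 10, and acid unmasks the target in step 11.
- Stereochemistry: the target has no stereocentre and its only alkene carries two identical methyl groups, so nothing needs to be controlled.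

Key step: step 10

Assumption: ethereal diazomethane is generated separately from N-methyl-N-nitroso-p-toluenesulfonamide and KOH and counted as a reagent; methoxyacetylene is not taken as purchasable and is made in step 8.

Step 1
Reactants: 1 4-bromo-3-methoxyphenol
Product: 2 1-bromo-2-methoxy-4-(methoxymethoxy)benzene
Conditions: MOMCl, iPr2NEt, CH2Cl2, 0 → 23 °C
Reagents that add atoms: chloromethyl methyl ether COCCl
Why: O-alkylation of the phenol with an α-chloro ether (MOM protection) gives an acetal-type ether that should withstand the bases, organometallics, light and heat to come and still fall to aqueous acid at the end.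

Step 2
Reactants: 2 1-bromo-2-methoxy-4-(methoxymethoxy)benzene
Product: 3 2-[2-methoxy-4-(methoxymethoxy)phenyl]-4,4,5,5-tetramethyl-1,3,2-dioxaborolane
Conditions: B2pin2, PdCl2(dppf) (3 mol %), KOAc, 1,4-dioxane, 90 °C
Reagents that add atoms: bis(pinacolato)diboron CC1(C)OB(OC1(C)C)B1OC(C)(C)C(C)(C)O1
Why: Miyaura borylation of an aryl bromide tolerates both ethers and gives a pinacol boronate that resists protodeboronation better than the free electron-rich boronic acid.

Step 3
Reactants: 3 2-[2-methoxy-4-(methoxymethoxy)phenyl]-4,4,5,5-tetramethyl-1,3,2-dioxaborolane; 4 methyl 4,5-dibromofuran-2-carboxylate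
Product: 5 methyl 4-bromo-5-[2-methoxy-4-(methoxymethoxy)phenyl]furan-2-carboxylate
Conditions: 3 (1.0 equiv), Pd(PPh3)4 (5 mol %), K2CO3, 1,4-dioxane/H2O, 80 °C
Reagents that add atoms: none
Why: In this site-selective Suzuki–Miyaura coupling, zerovalent palladium inserts faster into the C–Br bond next to the ring oxygen than into the β C–Br bond, as is established for 2,3-dibromofurans, so one equivalent of 3 should arylate C5 only.

Step 4
Reactants: 5 methyl 4-bromo-5-[2-methoxy-4-(methoxymethoxy)phenyl]furan-2-carboxylate
Product: 8 methyl 4-formyl-5-[2-methoxy-4-(methoxymethoxy)phenyl]furan-2-carboxylate, via furylmagnesium chloride 6 (not isolated), via magnesium hemiaminal alkoxide 7 (not isolated)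
Conditions: iPrMgCl·LiCl, THF, −30 °C; DMF, −30 → 0 °C; aq NH4Cl
Reagents that add atoms: N,N-dimethylformamide CN(C)C=O
Why: Bromine–magnesium exchange followed by Bouveault formylation should work because the ester speeds the exchange, the neighbouring aryl methoxy group can chelate magnesium, the methyl ester is not attacked at −30 °C, and the aldehyde is released from 7 only on quenching.

Step 5
Reactants: 8 methyl 4-formyl-5-[2-methoxy-4-(methoxymethoxy)phenyl]furan-2-carboxylate
Product: 9 methyl 4-(dimethoxymethyl)-5-[2-methoxy-4-(methoxymethoxy)phenyl]furan-2-carboxylate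
Conditions: HC(OMe)3, PPTS (cat.), MeOH, 23 °C; Et3N quench
Reagents that add atoms: trimethyl orthoformate COC(OC)OC; methanol CO
Why: Acid-catalysed acetalisation is driven by the orthoformate as water scavenger, PPTS at room temperature is too weak to cleave the aryl MOM ether, and the labile acetal is thereafter handled only on Et3N-treated silica.

Step 6
Reactants: 9 methyl 4-(dimethoxymethyl)-5-[2-methoxy-4-(methoxymethoxy)phenyl]furan-2-carboxylate
Product: 10 potassium 4-(dimethoxymethyl)-5-[2-methoxy-4-(methoxymethoxy)phenyl]furan-2-carboxylate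
Conditions: KOSiMe3, THF, 23 °C; filtration
Reagents that add atoms: potassium trimethylsilanolate C[Si](C)(C)[O-].[K+]
Why: Anhydrous methyl ester cleavage by a silanolate delivers the carboxylate salt as a precipitate, so the acid-sensitive acetal never meets the acidification that an ordinary saponification needs.

Step 7
Reactants: 10 potassium 4-(dimethoxymethyl)-5-[2-methoxy-4-(methoxymethoxy)phenyl]furan-2-carboxylate
Product: 12 2-diazo-1-{4-(dimethoxymethyl)-5-[2-methoxy-4-(methoxymethoxy)phenyl]furan-2-yl}ethan-1-one, via mixed carbonic anhydride 11 (not isolated)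
Conditions: ClCO2iBu, THF, −15 °C; CH2N2 (excess), Et2O, 0 → 23 °C
Reagents that add atoms: diazomethane C=[N+]=[N-]
Why: Acylation of diazomethane by a mixed carbonic anhydride (first stage of the Arndt–Eistert sequence) takes place at the more electrophilic furoyl carbonyl and releases no HCl, so acetal and MOM ether stay intact.

Step 8
Reactants: 13 2-chloro-1,1-dimethoxyethane (chloroacetaldehyde dimethyl acetal)
Product: 15 methoxyethyne (methoxyacetylene), via sodium methoxyacetylide 14 (not isolated)
Conditions: NaNH2 (3 equiv), liq. NH3, −33 °C; NH3 off; cold aq NaCl; distil into THF at −78 °C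
Reagents that add atoms: none
Why: This is the classical alkoxyacetylene synthesis, in which amide base removes methanol and HCl in two β-eliminations and deprotonates the alkyne, and protonation of 14 frees the volatile ynol ether, kept as a cold THF solution.

Step 9
Reactants: 15 methoxyethyne (methoxyacetylene); 16 1-bromo-3-methylbut-2-ene (prenyl bromide)
Product: 18 1-methoxy-5-methylhex-4-en-1-yne, via lithium methoxyacetylide 17 (not isolated)
Conditions: nBuLi (1.0 equiv), THF, −78 °C; 16, DMPU, −78 → 0 °C
Reagents that add atoms: none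
Why: SN2 alkylation of a lithium alkoxyacetylide at the unhindered CH2 of a primary allylic bromide gives the skipped enyne, and the absence of excess base and the low temperature should prevent its isomerisation into conjugation.

Step 10
Reactants: 12 2-diazo-1-{4-(dimethoxymethyl)-5-[2-methoxy-4-(methoxymethoxy)phenyl]furan-2-yl}ethan-1-one; 18 1-methoxy-5-methylhex-4-en-1-yne
Product: 23 3-(dimethoxymethyl)-6-methoxy-2-[2-methoxy-4-(methoxymethoxy)phenyl]-5-(3-methylbut-2-en-1-yl)-1-benzofuran-4-ol, via furylketene 19 (not isolated), via cyclobutenone 20 (not isolated), via dienylketene 21 (not isolated), via cyclohexadienone 22 (not isolated)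
Conditions: 18 (1.5 equiv), hν (medium-pressure Hg lamp, Pyrex, λ > 300 nm), degassed toluene, 25 °C; then 110 °C
Reagents that add atoms: none
Why: Light expels N2 from 12 and the furyl group shifts to the former diazo carbon (photochemical Wolff rearrangement, which makes C7–C7a) to give furylketene 19, whose carbonyl carbon is attacked by the prenyl-bearing carbon of 18 (C4–C5) before the oxocarbenium carbon closes onto the enolate carbon (C6–C7), a stepwise two-plus-two cycloaddition leading to cyclobutenone 20. Light or the final heating opens 20 in a four-electron electrocyclic reaction to dienylketene 21, ring A closes by a six-electron disrotatory electrocyclisation of the ketene carbon onto furan C3 (C3a–C4), and dienone 22 enolises to phenol 23. The closest known reaction is the Danheiser benzannulation in its diazoketone form, which is established for heteroaryl diazoketones, furans among them, with alkoxy- and siloxyalkynes. The selectivity needed is the orientation of the ketene–alkyne union, and the oxygen lone pair of 18 secures it by making the carbon remote from oxygen the nucleophile, so prenyl ends at C5 beside the new C4 hydroxyl and methoxy at C6; the site of closure is not in doubt, because the only carbon neighbour of the ketene-bearing furan carbon is the unsubstituted C3. No stereocentre survives (those of 20 and 22 are transient), and since the opening of 20 is reversible, the dienylketene isomer with the furan turned away from the ketene returns to 20 until all material drains through 21. The methyl ynol ether has no β-hydrogen for retro-ene loss at 110 °C, the prenyl alkene hangs on a single CH2 and cannot reach the ketene carbon, and halogen-free toluene with λ > 300 nm releases no acid, so acetal and MOM ether should come through.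

Step 11
Reactants: 23 3-(dimethoxymethyl)-6-methoxy-2-[2-methoxy-4-(methoxymethoxy)phenyl]-5-(3-methylbut-2-en-1-yl)-1-benzofuran-4-ol
Product: 24 4-hydroxy-2-(4-hydroxy-2-methoxyphenyl)-6-methoxy-5-(3-methylbut-2-en-1-yl)-1-benzofuran-3-carbaldehyde (the target)
Conditions: 3 M aq HCl, THF, 40 °C
Reagents that add atoms: water O
Why: Acid-catalysed hydrolysis removes both acetal-type groups in one operation; the dimethyl acetal goes first, and the C4 hydroxyl, then hydrogen-bonded to the new aldehyde, is a poor nucleophile toward the prenyl alkene while the MOM ether is cleaved.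

**Compound list**
1 | 4-bromo-3-methoxyphenol | COc1cc(O)ccc1Br | starting material
2 | 1-bromo-2-methoxy-4-(methoxymethoxy)benzene | COCOc1ccc(Br)c(OC)c1 | intermediate
3 | 2-[2-methoxy-4-(methoxymethoxy)phenyl]-4,4,5,5-tetramethyl-1,3,2-dioxaborolane | COCOc1ccc(B2OC(C)(C)C(C)(C)O2)c(OC)c1 | intermediate
4 | methyl 4,5-dibromofuran-2-carboxylate | COC(=O)c1cc(Br)c(Br)o1 | starting material
5 | methyl 4-bromo-5-[2-methoxy-4-(methoxymethoxy)phenyl]furan-2-carboxylate | COCOc1ccc(-c2oc(C(=O)OC)cc2Br)c(OC)c1 | intermediate
6 | {5-(methoxycarbonyl)-2-[2-methoxy-4-(methoxymethoxy)phenyl]furan-3-yl}magnesium chloride (formed in situ) | COCOc1ccc(-c2oc(C(=O)OC)cc2[Mg]Cl)c(OC)c1 | intermediate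
7 | chloromagnesium alkoxide of methyl 4-[(dimethylamino)(hydroxy)methyl]-5-[2-methoxy-4-(methoxymethoxy)phenyl]furan-2-carboxylate (formed in situ) | COCOc1ccc(-c2oc(C(=O)OC)cc2C(O[Mg]Cl)N(C)C)c(OC)c1 | intermediate
8 | methyl 4-formyl-5-[2-methoxy-4-(methoxymethoxy)phenyl]furan-2-carboxylate | COCOc1ccc(-c2oc(C(=O)OC)cc2C=O)c(OC)c1 | intermediate
9 | methyl 4-(dimethoxymethyl)-5-[2-methoxy-4-(methoxymethoxy)phenyl]furan-2-carboxylate | COCOc1ccc(-c2oc(C(=O)OC)cc2C(OC)OC)c(OC)c1 | intermediate
10 | potassium 4-(dimethoxymethyl)-5-[2-methoxy-4-(methoxymethoxy)phenyl]furan-2-carboxylate | COCOc1ccc(-c2oc(C(=O)[O-])cc2C(OC)OC)c(OC)c1.[K+] | intermediate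
11 | 4-(dimethoxymethyl)-5-[2-methoxy-4-(methoxymethoxy)phenyl]furan-2-carboxylic 2-methylpropyl carbonic anhydride (formed in situ) | COCOc1ccc(-c2oc(C(=O)OC(=O)OCC(C)C)cc2C(OC)OC)c(OC)c1 | intermediate
12 | 2-diazo-1-{4-(dimethoxymethyl)-5-[2-methoxy-4-(methoxymethoxy)phenyl]furan-2-yl}ethan-1-one | COCOc1ccc(-c2oc(C(=O)C=[N+]=[N-])cc2C(OC)OC)c(OC)c1 | intermediate
13 | 2-chloro-1,1-dimethoxyethane | COC(CCl)OC | starting material
14 | sodium methoxyacetylide (formed in situ) | COC#[C-].[Na+] | intermediate
15 | methoxyethyne | COC#C | intermediate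
16 | 1-bromo-3-methylbut-2-ene | CC(C)=CCBr | starting material
17 | lithium methoxyacetylide (formed in situ) | COC#[C-].[Li+] | intermediate
18 | 1-methoxy-5-methylhex-4-en-1-yne | COC#CCC=C(C)C | intermediate
19 | 2-{4-(dimethoxymethyl)-5-[2-methoxy-4-(methoxymethoxy)phenyl]furan-2-yl}ethen-1-one (furylketene, formed in situ) | O=C=Cc1cc(C(OC)OC)c(-c2ccc(OCOC)cc2OC)o1 | intermediate
20 | 4-{4-(dimethoxymethyl)-5-[2-methoxy-4-(methoxymethoxy)phenyl]furan-2-yl}-3-methoxy-2-(3-methylbut-2-en-1-yl)cyclobut-2-en-1-one (racemic, formed in situ) | O=C1C(CC=C(C)C)=C(OC)C1c1cc(C(OC)OC)c(-c2ccc(OCOC)cc2OC)o1 | intermediate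
21 | (3E)-4-{4-(dimethoxymethyl)-5-[2-methoxy-4-(methoxymethoxy)phenyl]furan-2-yl}-3-methoxy-2-(3-methylbut-2-en-1-yl)buta-1,3-dien-1-one (furan cis to the ketene carbon chain, formed in situ) | O=C=C(CC=C(C)C)/C(OC)=C\c1cc(C(OC)OC)c(-c2ccc(OCOC)cc2OC)o1 | intermediate
22 | 3-(dimethoxymethyl)-6-methoxy-2-[2-methoxy-4-(methoxymethoxy)phenyl]-5-(3-methylbut-2-en-1-yl)-1-benzofuran-4(3aH)-one (racemic, formed in situ) | O=C1C(CC=C(C)C)=C(OC)C=C2OC(c3ccc(OCOC)cc3OC)=C(C(OC)OC)C12 | intermediate
23 | 3-(dimethoxymethyl)-6-methoxy-2-[2-methoxy-4-(methoxymethoxy)phenyl]-5-(3-methylbut-2-en-1-yl)-1-benzofuran-4-ol | COCOc1ccc(-c2oc3cc(OC)c(CC=C(C)C)c(O)c3c2C(OC)OC)c(OC)c1 | intermediate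
24 | 4-hydroxy-2-(4-hydroxy-2-methoxyphenyl)-6-methoxy-5-(3-methylbut-2-en-1-yl)-1-benzofuran-3-carbaldehyde | COc1cc(O)ccc1-c1oc2cc(OC)c(CC=C(C)C)c(O)c2c1C=O | target

**Step count**
- Total steps: 11.
- Longest linear sequence: 9 (steps 1–7, 10, 11); steps 8 and 9 form the side branch.

**Steps most likely to fail**

Step 10.
- Several processes could erode the cascade. The arylfuran chromophore and the product may screen the light, or the product may degrade photochemically. The ring opening of 20 that turns the furan inward may be slow beside the bulky acetal. The ketene may dimerise or acylate the product phenol.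
- The fallback sets out from 12 and makes the same ketene in the dark.
- Wolff rearrangement catalysed by PhCO2Ag with Et3N in aqueous dioxane would give {4-(dimethoxymethyl)-5-[2-methoxy-4-(methoxymethoxy)phenyl]furan-2-yl}acetic acid F1.
- 1-Chloro-N,N,2-trimethylprop-1-en-1-amine would convert it under neutral conditions into {4-(dimethoxymethyl)-5-[2-methoxy-4-(methoxymethoxy)phenyl]furan-2-yl}acetyl chloride F2.
- Slow addition of F2 to Et3N and 18 in toluene would generate 19 by dehydrochlorination and trap it as 20.
- Compound 20 is then isolated and heated in toluene at 110 °C, and the route is rejoined at 23.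

Step 4.
- Halogen–metal exchange at the β position may be sluggish, which would let the Grignard reagent add to the ester. Protonation of the furylmagnesium species would cause simple loss of bromine.
- The fallback sets out from 5 and replaces the organomagnesium chemistry by cross-coupling and oxidative cleavage.
- Suzuki–Miyaura vinylation with 4,4,5,5-tetramethyl-2-vinyl-1,3,2-dioxaborolane (Pd(PPh3)4, K2CO3, aqueous dioxane) would give methyl 4-ethenyl-5-[2-methoxy-4-(methoxymethoxy)phenyl]furan-2-carboxylate F3.
- Lemieux–Johnson cleavage (OsO4 cat., NaIO4, 2,6-lutidine, aqueous dioxane) rejoins the route at 8.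

Step 11.
- While the slower MOM cleavage proceeds, protonation of the prenyl alkene may lead to ring closure by the C4 hydroxyl or to hydration.
- The fallback sets out from 23 and avoids strong Brønsted acid by unmasking in two stages.
- PPTS in wet acetone at 23 °C would hydrolyse only the acetal, giving 4-hydroxy-6-methoxy-2-[2-methoxy-4-(methoxymethoxy)phenyl]-5-(3-methylbut-2-en-1-yl)-1-benzofuran-3-carbaldehyde F4.
- Me3SiOTf with 2,2′-bipyridyl in CH2Cl2 at 0 °C would then transfer the methoxymethyl group to the pyridine nitrogen. This leaves 6-methoxy-2-[2-methoxy-4-(trimethylsilyloxy)phenyl]-5-(3-methylbut-2-en-1-yl)-4-(trimethylsilyloxy)-1-benzofuran-3-carbaldehyde F5.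
- Addition of water desilylates F5, and the route is rejoined at 24.

**Further compounds**
F1 | step 10 | {4-(dimethoxymethyl)-5-[2-methoxy-4-(methoxymethoxy)phenyl]furan-2-yl}acetic acid | COCOc1ccc(-c2oc(CC(=O)O)cc2C(OC)OC)c(OC)c1
F2 | step 10 | {4-(dimethoxymethyl)-5-[2-methoxy-4-(methoxymethoxy)phenyl]furan-2-yl}acetyl chloride | COCOc1ccc(-c2oc(CC(=O)Cl)cc2C(OC)OC)c(OC)c1
F3 | step 4 | methyl 4-ethenyl-5-[2-methoxy-4-(methoxymethoxy)phenyl]furan-2-carboxylate | COCOc1ccc(-c2oc(C(=O)OC)cc2C=C)c(OC)c1
F4 | step 11 | 4-hydroxy-6-methoxy-2-[2-methoxy-4-(methoxymethoxy)phenyl]-5-(3-methylbut-2-en-1-yl)-1-benzofuran-3-carbaldehyde | COCOc1ccc(-c2oc3cc(OC)c(CC=C(C)C)c(O)c3c2C=O)c(OC)c1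
F5 | step 11 | 6-methoxy-2-[2-methoxy-4-(trimethylsilyloxy)phenyl]-5-(3-methylbut-2-en-1-yl)-4-(trimethylsilyloxy)-1-benzofuran-3-carbaldehyde | COc1cc(O[Si](C)(C)C)ccc1-c1oc2cc(OC)c(CC=C(C)C)c(O[Si](C)(C)C)c2c1C=O
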